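**Retrosynthetic overview**

- Feature: rings A and B are 4-bromofuran-2(5H)-ones (O1, C2=O, C3, C4–Br, spiro C5) on neighbouring carbons of cyclobutane ring C. In each, the C3–C4 bond ties the α-carbon of an acyl group on O1 to a carboxyl carbon on C5, so each ring is a tetronic acid (C4–OH in place of C4–Br).
- Key disconnection: both C3–C4 bonds at once, by a twofold Dieckmann condensation of a dimethyl 3,4-dibromocyclobutane-1,2-dicarboxylate whose trans oxygens on C1 and C2 carry hexanoyl and (R)-3-silyloxyhexanoyl groups. C4 bromination, desilylation and acetylation follow.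
- Ring C with its all-trans O/Br/Br/O pattern: 4π photocyclization of a 3-hexanoyloxy-2-pyrone-6-carboxylate to the bicyclic β-lactone (the cis lactone fusion fixes the trans diol), anti addition of Br2, then lactone methanolysis.
- Order of ring formation: ring C (step 3), then rings A and B together (step 9). The racemic ring C is resolved as diastereomers when the (R) side-chain acid is attached (step 8).
- The alkene is brominated while locked in the bicycle, so no free trans-3,4-dioxycyclobutene (prone to conrotatory opening) is handled. No alkoxide is generated next to the ring esters, which would invite retro-aldol cleavage.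

Key step: step 9

Assumption: 1 (the dehydration product of galactaric acid) and 8 are taken as purchasable; 5, 6 and 7 are racemic and are named and drawn as the enantiomer that ends in 17.

**Route**

Step 1
Reactants: 1 3-hydroxy-2-oxo-2H-pyran-6-carboxylic acid
Product: 2 methyl 3-hydroxy-2-oxo-2H-pyran-6-carboxylate
Conditions: MeOH, H2SO4 (cat.), 60 °C
Reagents that add atoms: methanol, CO
Why: Fischer esterification of the carboxylic acid; the enolic 3-hydroxyl and the pyrone ring should survive acidic methanol.

Step 2
Reactants: 2 methyl 3-hydroxy-2-oxo-2H-pyran-6-carboxylate; 3 hexanoyl chloride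
Product: 4 methyl 3-(hexanoyloxy)-2-oxo-2H-pyran-6-carboxylate
Conditions: Et3N, CH2Cl2, 0 °C
Reagents that add atoms: none
Why: O-acylation of the acidic enol hydroxyl by an acid chloride (esterification), which puts the ring A acyl group on while this oxygen is still unhindered.

Step 3
Reactants: 4 methyl 3-(hexanoyloxy)-2-oxo-2H-pyran-6-carboxylate
Product: 5 methyl 4-(hexanoyloxy)-3-oxo-2-oxabicyclo[2.2.0]hex-5-ene-1-carboxylate (cis-fused; racemic)
Conditions: hν (300–350 nm, Pyrex), degassed CH2Cl2 (0.01 M), −20 °C, flow cell; solvent removed at 0 °C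
Reagents that add atoms: none
Why: Photochemical disrotatory 4π electrocyclization of the 2-pyrone diene (C3 to C6) to its bicyclic β-lactone valence isomer; the four-membered lactone can only be cis-fused, which places the lactone oxygen on C1 and the acyloxy oxygen on C4 on opposite faces of the new ring C (the later trans diol), and the product is racemic.

Step 4
Reactants: 5 methyl 4-(hexanoyloxy)-3-oxo-2-oxabicyclo[2.2.0]hex-5-ene-1-carboxylate
Product: 6 methyl (5-endo,6-exo)-5,6-dibromo-4-(hexanoyloxy)-3-oxo-2-oxabicyclo[2.2.0]hexane-1-carboxylate (racemic)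
Conditions: Br2 (1.05 equiv), CH2Cl2, −78 → −40 °C, dark
Reagents that add atoms: bromine, BrBr
Why: Ionic anti addition of bromine to the cyclobutene: the bromonium ion should form on the open exo face, where neither the ester nor the acyloxy group can take part, and bromide should open it from the endo face at C5, beside the electrophilic lactone carbonyl carbon and not at C6 beside the lone pairs of the ring oxygen, which puts Br on C6 exo and Br on C5 endo, each trans to the oxygen on the neighbouring bridgehead.

Step 5
Reactants: 6 methyl (5-endo,6-exo)-5,6-dibromo-4-(hexanoyloxy)-3-oxo-2-oxabicyclo[2.2.0]hexane-1-carboxylate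
Product: 7 dimethyl rac-(1R,2R,3R,4R)-3,4-dibromo-1-(hexanoyloxy)-2-hydroxycyclobutane-1,2-dicarboxylate
Conditions: MeOH, camphorsulfonic acid (10 mol %), CH2Cl2, 0 °C → rt
Reagents that add atoms: methanol, CO
Why: Acid-catalysed methanolysis of the strained β-lactone by acyl–oxygen cleavage (the quaternary, ester-bearing C–O carbon can neither ionize nor be displaced), with retention at both ring carbons; acid is chosen over base so that no alkoxide arises that could open the 2-hydroxycyclobutanecarboxylate by retro-aldol cleavage or close an epoxide on the anti bromide.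

Step 6
Reactants: 8 methyl (R)-3-hydroxyhexanoate
Product: 9 methyl (R)-3-[(tert-butyldimethylsilyl)oxy]hexanoate
Conditions: TBSCl, imidazole, DMF, rt
Reagents that add atoms: tert-butyl(chloro)dimethylsilane, CC(C)(C)[Si](C)(C)Cl
Why: Imidazole-promoted silylation of the secondary alcohol; the stereocentre is not involved.

Step 7
Reactants: 9 methyl (R)-3-[(tert-butyldimethylsilyl)oxy]hexanoate
Product: 10 (R)-3-[(tert-butyldimethylsilyl)oxy]hexanoic acid
Conditions: LiOH·H2O, THF/MeOH/H2O, 0 °C → rt; then aq. HCl to pH 3
Reagents that add atoms: lithium hydroxide, [Li+].[OH-]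
Why: Saponification of the methyl ester; the carbinol centre is β to the carbonyl and the silyl ether should hold at room temperature.

Step 8
Reactants: 7 dimethyl rac-(1R,2R,3R,4R)-3,4-dibromo-1-(hexanoyloxy)-2-hydroxycyclobutane-1,2-dicarboxylate; 10 (R)-3-[(tert-butyldimethylsilyl)oxy]hexanoic acid
Product: 12 dimethyl (1R,2R,3R,4R)-3,4-dibromo-1-(hexanoyloxy)-2-{[(3R)-3-(tert-butyldimethylsilyloxy)hexanoyl]oxy}cyclobutane-1,2-dicarboxylate, via acid chloride 11 (not isolated)
Conditions: 10, Me2C=C(Cl)NMe2, CH2Cl2, 0 °C; then 7, pyridine, DMAP, CH2Cl2, 0 → 40 °C; silica chromatography (preparative HPLC if needed)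
Reagents that add atoms: none
Why: DMAP-catalysed acyl transfer from an acid chloride (made under neutral conditions) to the tertiary alcohol without forming an alkoxide; no stereocentre is made, and because racemic 7 meets the single (R) acid, 12 should form together with the diastereomeric ester of the (1S,2S,3S,4S) ring C enantiomer, which is removed by chromatography, with the assignment to be secured by X-ray analysis using bromine anomalous dispersion.

Step 9
Reactants: 12 dimethyl (1R,2R,3R,4R)-3,4-dibromo-1-(hexanoyloxy)-2-{[(3R)-3-(tert-butyldimethylsilyloxy)hexanoyl]oxy}cyclobutane-1,2-dicarboxylate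
Product: 14 11,12-dibromo-3-butyl-4,10-dihydroxy-9-[(1R)-1-(tert-butyldimethylsilyloxy)butyl]-1,7-dioxadispiro[4.0.4.2]dodeca-3,9-diene-2,8-dione (bis-tetronic acid; ring C centres as in 12), via ring A monotetronic acid 13 (not isolated)
Conditions: LiN(SiMe3)2 (4.5 equiv), THF, −78 → −40 °C; then cold aq. HCl (pH 2)
Reagents that add atoms: none
Why: LiN(SiMe3)2 turns each acyloxy CH2 into a lithium ester enolate, which adds to the methyl ester on the same ring carbon and expels methoxide; the furan-2,4-dione so formed is deprotonated at once to the tetronate, which makes each closure irreversible (Dieckmann condensation of α-acyloxy esters, the standard entry to 3-alkyltetronic acids). Ring A (hexanoate arm on C1) and ring B (silyloxyhexanoate arm on C2) each close 5-exo-trig. No stereocentre is made: C1 and C2 of ring C are quaternary and cannot epimerize, and the side-chain carbinol is β to the enolate, where the silyl ether is a poor leaving group at −78 °C. The step needs chemoselectivity for the geminal ester; attack on the cis-vicinal ester would be 6-exo and give a cis-fused bicyclo[4.2.0] keto lactone, and C-alkylation would displace the anti ring bromide, but the geminal carbonyl is two atoms nearer and the bromide is secondary, neopentyl-like and on a four-membered ring. Excess base is used because each tetronate consumes one equivalent, and the mixture is kept cold so that the enolate of this ester of a stabilized tertiary alkoxide does not fragment to a ketene.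

Step 10
Reactants: 14 bis-tetronic acid
Product: 15 (5S,6S,11R,12R)-4,10,11,12-tetrabromo-3-butyl-9-[(1R)-1-(tert-butyldimethylsilyloxy)butyl]-1,7-dioxadispiro[4.0.4.2]dodeca-3,9-diene-2,8-dione
Conditions: (COBr)2, DMF, CH2Cl2, 0 °C → rt
Reagents that add atoms: oxalyl bromide, BrC(=O)C(=O)Br
Why: Vilsmeier-type deoxybromination of a vinylogous acid: each tetronic acid oxygen adds to the bromoiminium salt made from oxalyl bromide and DMF, and bromide then replaces the activated oxygen at C4 by addition–elimination at an sp2 carbon, while the silyl ether keeps the side-chain oxygen away from the reagent.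

Step 11
Reactants: 15 tetrabromide silyl ether
Product: 16 (5S,6S,11R,12R)-4,10,11,12-tetrabromo-3-butyl-9-[(1R)-1-hydroxybutyl]-1,7-dioxadispiro[4.0.4.2]dodeca-3,9-diene-2,8-dione
Conditions: 48% aq. HF, MeCN, 0 °C → rt
Reagents that add atoms: none
Why: Acidic cleavage of the silyl ether by HF, driven by Si–F bond formation, in the absence of amines and basic fluoride, which could attack the 4-bromobutenolides by addition–elimination; the carbinol C–O bond is not touched, so its configuration is kept.

Step 12
Reactants: 16 tetrabromo alcohol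
Product: 17 CNP0268004.1, (5S,6S,11R,12R)-9-[(1R)-1-acetoxybutyl]-4,10,11,12-tetrabromo-3-butyl-1,7-dioxadispiro[4.0.4.2]dodeca-3,9-diene-2,8-dione
Conditions: Ac2O, Sc(OTf)3 (2 mol %), MeCN, 0 °C
Reagents that add atoms: acetic anhydride, CC(=O)OC(C)=O
Why: Lewis acid-catalysed acetylation of the secondary alcohol, again without nucleophilic amines; only the O–H bond reacts, so the carbinol configuration is kept.

**Compound list**

1 | 3-hydroxy-2-oxo-2H-pyran-6-carboxylic acid | OC(=O)C1=CC=C(O)C(=O)O1 | starting material
2 | methyl 3-hydroxy-2-oxo-2H-pyran-6-carboxylate | COC(=O)C1=CC=C(O)C(=O)O1 | intermediate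
3 | hexanoyl chloride | CCCCCC(=O)Cl | starting material
4 | methyl 3-(hexanoyloxy)-2-oxo-2H-pyran-6-carboxylate | CCCCCC(=O)OC1=CC=C(C(=O)OC)OC1=O | intermediate
5 | methyl 4-(hexanoyloxy)-3-oxo-2-oxabicyclo[2.2.0]hex-5-ene-1-carboxylate (cis-fused; racemic, one enantiomer drawn) | CCCCCC(=O)O[C@@]12C(=O)O[C@]1(C(=O)OC)C=C2 | intermediate
6 | methyl (5-endo,6-exo)-5,6-dibromo-4-(hexanoyloxy)-3-oxo-2-oxabicyclo[2.2.0]hexane-1-carboxylate (racemic, one enantiomer drawn) | CCCCCC(=O)O[C@@]12C(=O)O[C@]1(C(=O)OC)[C@@H](Br)[C@@H]2Br | intermediate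
7 | dimethyl rac-(1R,2R,3R,4R)-3,4-dibromo-1-(hexanoyloxy)-2-hydroxycyclobutane-1,2-dicarboxylate (oxygens trans, bromines trans, each Br trans to the oxygen on the neighbouring carbon) | COC(=O)[C@@]1(OC(=O)CCCCC)[C@@H](Br)[C@H](Br)[C@@]1(C(=O)OC)O | intermediate
8 | methyl (R)-3-hydroxyhexanoate | COC(=O)C[C@@H](CCC)O | starting material
9 | methyl (R)-3-[(tert-butyldimethylsilyl)oxy]hexanoate | COC(=O)C[C@@H](CCC)O[Si](C)(C)C(C)(C)C | intermediate
10 | (R)-3-[(tert-butyldimethylsilyl)oxy]hexanoic acid | OC(=O)C[C@@H](CCC)O[Si](C)(C)C(C)(C)C | intermediate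
11 | (R)-3-[(tert-butyldimethylsilyl)oxy]hexanoyl chloride (not isolated) | ClC(=O)C[C@@H](CCC)O[Si](C)(C)C(C)(C)C | intermediate
12 | dimethyl (1R,2R,3R,4R)-3,4-dibromo-1-(hexanoyloxy)-2-{[(3R)-3-(tert-butyldimethylsilyloxy)hexanoyl]oxy}cyclobutane-1,2-dicarboxylate | COC(=O)[C@@]1(OC(=O)CCCCC)[C@@H](Br)[C@H](Br)[C@@]1(C(=O)OC)OC(=O)C[C@@H](CCC)O[Si](C)(C)C(C)(C)C | intermediate
13 | ring A monotetronic acid: ring A closed on C1 of ring C, methyl ester and (R)-3-silyloxyhexanoate still open on C2 (not isolated) | CCCCC1=C(O)[C@@]2(OC1=O)[C@@H](Br)[C@H](Br)[C@@]2(C(=O)OC)OC(=O)C[C@@H](CCC)O[Si](C)(C)C(C)(C)C | intermediate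
14 | 11,12-dibromo-3-butyl-4,10-dihydroxy-9-[(1R)-1-(tert-butyldimethylsilyloxy)butyl]-1,7-dioxadispiro[4.0.4.2]dodeca-3,9-diene-2,8-dione (ring C centres as in 12) | CCCCC1=C(O)[C@@]2(OC1=O)[C@@H](Br)[C@H](Br)[C@@]21OC(=O)C([C@@H](CCC)O[Si](C)(C)C(C)(C)C)=C1O | intermediate
15 | (5S,6S,11R,12R)-4,10,11,12-tetrabromo-3-butyl-9-[(1R)-1-(tert-butyldimethylsilyloxy)butyl]-1,7-dioxadispiro[4.0.4.2]dodeca-3,9-diene-2,8-dione | CCCCC1=C(Br)[C@@]2(OC1=O)[C@@H](Br)[C@H](Br)[C@@]21OC(=O)C([C@@H](CCC)O[Si](C)(C)C(C)(C)C)=C1Br | intermediate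
16 | (5S,6S,11R,12R)-4,10,11,12-tetrabromo-3-butyl-9-[(1R)-1-hydroxybutyl]-1,7-dioxadispiro[4.0.4.2]dodeca-3,9-diene-2,8-dione | CCCCC1=C(Br)[C@@]2(OC1=O)[C@@H](Br)[C@H](Br)[C@@]21OC(=O)C([C@@H](CCC)O)=C1Br | intermediate
17 | CNP0268004.1, (5S,6S,11R,12R)-9-[(1R)-1-acetoxybutyl]-4,10,11,12-tetrabromo-3-butyl-1,7-dioxadispiro[4.0.4.2]dodeca-3,9-diene-2,8-dione | CCCCC1=C(Br)[C@@]2(OC1=O)[C@@H](Br)[C@H](Br)[C@@]21OC(=O)C([C@@H](CCC)OC(C)=O)=C1Br | target

**Totals**

Total step count: 12
Longest linear sequence: 10 steps (steps 1–5 and 8–12)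

**Steps most likely to fail**

1. Step 4. The bromide may open the exo bromonium ion at C6 and not at C5, which would give the other trans-dibromide, or the strained bicyclic cation may rearrange before it is captured. Fallback from 5 back to 6: 5 is epoxidized on the exo face with dimethyldioxirane (acetone, −20 °C) to the exo-5,6-epoxide F1. MgBr2·OEt2 then opens the epoxide from the endo face to the 5-endo-bromo-6-exo-hydroxy lactone F2, to its regioisomer the 6-endo-bromo-5-exo-hydroxy lactone F3, or to both. With PPh3/CBr4 the exo hydroxyl of either bromohydrin is activated and should leave with help from the anti bromine, so both give the same endo-bridged bromonium ion. Bromide then opens this ion on the open exo face, where the choice is between C6 beside the ester carbon and C5 beside the acyloxy oxygen; attack at C6 gives 6. The regiochemistry is thus decided on the other face and by other flanking groups than in the direct addition.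

2. Step 9. The ring B enolate may lose silanolate by β-elimination before it cyclizes, an enolate may fragment to a ketene on warming, or the second closure may stall. Fallback from 12 back to 14: aq. HF in MeCN removes the side-chain silyl group to give the hydroxy diester F4. Excess LiN(iPr)2 (THF, −78 → −30 °C) then makes the alkoxide together with both enolates; an enolate with a β-oxide cannot eliminate. The twofold Dieckmann closure gives the lithium salt of the hydroxy bis-tetronic acid F5, which is not isolated because 3-(1-hydroxyalkyl)tetronic acids lose water easily. TBSOTf is added to the same flask to give the tris-silyl derivative F6, whose two silyl tetronate groups are hydrolysed in the acidic work-up, leaving 14.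

3. Step 8. The crowded, weakly nucleophilic tertiary hydroxyl may not be acylated before the activated β-silyloxy acid decomposes, and the two diastereomers may not separate. Fallback from 7 back to 12: 5-butanoyl-2,2-dimethyl-1,3-dioxane-4,6-dione F7 (from Meldrum's acid, butanoyl chloride and pyridine) is heated with 7 in toluene at 90 °C. The butanoylketene set free adds to the tertiary alcohol, a reaction that tolerates very hindered alcohols, and gives the 3-oxohexanoate F8. Asymmetric hydrogenation of the ketone (RuCl2[(R)-BINAP], H2, MeOH) should give the (R)-carbinol as the hydroxy diester F4 and its ring C diastereomer F9, which are separated as free alcohols. F4 is silylated (TBSOTf, 2,6-lutidine, CH2Cl2, −78 °C) to 12.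

**Further compounds**

F1 | step 4 | exo-5,6-epoxide of 5 (methyl 5,6-epoxy-4-(hexanoyloxy)-3-oxo-2-oxabicyclo[2.2.0]hexane-1-carboxylate) | CCCCCC(=O)O[C@@]12C(=O)O[C@]1(C(=O)OC)[C@H]3O[C@@H]23
F2 | step 4 | methyl 5-endo-bromo-4-(hexanoyloxy)-6-exo-hydroxy-3-oxo-2-oxabicyclo[2.2.0]hexane-1-carboxylate | CCCCCC(=O)O[C@@]12C(=O)O[C@]1(C(=O)OC)[C@@H](O)[C@@H]2Br
F3 | step 4 | methyl 6-endo-bromo-4-(hexanoyloxy)-5-exo-hydroxy-3-oxo-2-oxabicyclo[2.2.0]hexane-1-carboxylate | CCCCCC(=O)O[C@@]12C(=O)O[C@]1(C(=O)OC)[C@H](Br)[C@H]2O
F4 | step 9 | dimethyl (1R,2R,3R,4R)-3,4-dibromo-1-(hexanoyloxy)-2-{[(3R)-3-hydroxyhexanoyl]oxy}cyclobutane-1,2-dicarboxylate | COC(=O)[C@@]1(OC(=O)CCCCC)[C@@H](Br)[C@H](Br)[C@@]1(C(=O)OC)OC(=O)C[C@@H](CCC)O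
F5 | step 9 | 11,12-dibromo-3-butyl-4,10-dihydroxy-9-[(1R)-1-hydroxybutyl]-1,7-dioxadispiro[4.0.4.2]dodeca-3,9-diene-2,8-dione (formed as its lithium salt) | CCCCC1=C(O)[C@@]2(OC1=O)[C@@H](Br)[C@H](Br)[C@@]21OC(=O)C([C@@H](CCC)O)=C1O
F6 | step 9 | tris-silyl derivative of F5 (both tetronate oxygens and the side-chain oxygen as tert-butyldimethylsilyl ethers) | CCCCC1=C(O[Si](C)(C)C(C)(C)C)[C@@]2(OC1=O)[C@@H](Br)[C@H](Br)[C@@]21OC(=O)C([C@@H](CCC)O[Si](C)(C)C(C)(C)C)=C1O[Si](C)(C)C(C)(C)C
F7 | step 8 | 5-butanoyl-2,2-dimethyl-1,3-dioxane-4,6-dione | CCCC(=O)C1C(=O)OC(C)(C)OC1=O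
F8 | step 8 | dimethyl rac-(1R,2R,3R,4R)-3,4-dibromo-1-(hexanoyloxy)-2-[(3-oxohexanoyl)oxy]cyclobutane-1,2-dicarboxylate | COC(=O)[C@@]1(OC(=O)CCCCC)[C@@H](Br)[C@H](Br)[C@@]1(C(=O)OC)OC(=O)CC(=O)CCC
F9 | step 8 | diastereomer of F4 with enantiomeric ring C, (1S,2S,3S,4S), and the same (3R) carbinol | COC(=O)[C@]1(OC(=O)CCCCC)[C@H](Br)[C@@H](Br)[C@]1(C(=O)OC)OC(=O)C[C@@H](CCC)O
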